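**Retrosynthetic overview**
1. Target ⇒ its hexa-O-benzyl ether (global hydrogenolysis last); the galloyl ester sits on the future 7-O from the first step.
2. C3 carbinol ⇒ flavan-3-one (hydride anti to the 2-aryl group) ⇒ 3-ethylidene flavan (oxidative cleavage of the exocyclic C=C).
3. Pyran ring C ⇒ hetero-Diels–Alder of an A-ring ortho-quinone methide with the aryl-bearing C=C of an axially chiral allene (forms O1–C2 and C3–C4; the axis sets C2).
4. Quinone methide ⇒ 2,4,6-trihydroxybenzaldehyde, 4-O-galloylated then reduced; allene ⇒ anti-SN2′ arylation of (R)-but-3-yn-2-yl mesylate (bought centre → axis → C2 → C3).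
5. Ring order: rings A, B and the galloyl ring are bought; ring C is the only ring made, in the cycloaddition.

Assumption: 5-bromo-1,2,3-tris(benzyloxy)benzene, 3,4,5-tris(benzyloxy)benzoyl chloride and (R)-but-3-yn-2-ol are bought as catalogue compounds.

The cycloaddition of an ortho-quinone methide with an aryl allene (step 5) is a design by analogy with styrene cycloadditions, not a reaction with direct precedent.

**Step 1**
Reactants: 1 2,4,6-trihydroxybenzaldehyde; 2 3,4,5-tris(benzyloxy)benzoyl chloride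
Product: 3 4-formyl-3,5-dihydroxyphenyl 3,4,5-tris(benzyloxy)benzoate
Conditions: 2 (1.0 equiv), i-Pr2NEt (1.1 equiv), THF, −20 → 0 °C
Reagents that add atoms: none
Why: Einhorn-type O-acylation, selective because the 4-OH is para to the formyl group (most acidic) and the only phenol not hydrogen-bonded to the carbonyl, which fixes the future 7-O-gallate position; no stereocentre is formed.

**Step 2**
Reactants: 3 4-formyl-3,5-dihydroxyphenyl 3,4,5-tris(benzyloxy)benzoate
Product: 4 3,5-dihydroxy-4-(hydroxymethyl)phenyl 3,4,5-tris(benzyloxy)benzoate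
Conditions: NaBH4, THF/i-PrOH, 0 °C; pH 6 phosphate buffer; used crude
Reagents that add atoms: none
Why: Chemoselective borohydride reduction of the aldehyde at low temperature leaves the hindered, electron-rich aryl benzoate intact and gives the labile salicyl alcohol; no stereocentre is formed.

**Step 3**
Reactants: 5 (2R)-but-3-yn-2-ol
Product: 6 (2R)-but-3-yn-2-yl methanesulfonate
Conditions: MsCl, Et3N, CH2Cl2, −30 → 0 °C
Reagents that add atoms: methanesulfonyl chloride, CS(=O)(=O)Cl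
Why: Mesylation (O-sulfonylation) takes place at oxygen only, so the bought (R) centre is retained unchanged.

**Step 4**
Reactants: 7 5-bromo-1,2,3-tris(benzyloxy)benzene; 6 (2R)-but-3-yn-2-yl methanesulfonate
Product: 10 (Sa)-1,2,3-tris(benzyloxy)-5-(buta-1,2-dien-1-yl)benzene, via aryl Grignard reagent 8 (not isolated), via arylcopper reagent 9 (not isolated)
Conditions: Mg, THF, 40 °C; CuBr·SMe2 (1 equiv), LiBr, THF, −60 °C; then 6, −60 → −30 °C
Reagents that add atoms: none
Why: Magnesium insertion and transmetalation give an arylcopper(I) reagent that displaces the propargylic mesylate in an anti-selective SN2′ (1,3-) substitution, so the bought (R) centre is converted stereospecifically into the (Sa) axis of the allene.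

**Step 5**
Reactants: 4 3,5-dihydroxy-4-(hydroxymethyl)phenyl 3,4,5-tris(benzyloxy)benzoate; 10 (Sa)-1,2,3-tris(benzyloxy)-5-(buta-1,2-dien-1-yl)benzene
Product: 12 (2S,3Z)-3-ethylidene-5-hydroxy-2-[3,4,5-tris(benzyloxy)phenyl]-3,4-dihydro-2H-chromen-7-yl 3,4,5-tris(benzyloxy)benzoate, via ortho-quinone methide 11 (not isolated)
Conditions: 10 (2 equiv), 4 added over 4 h, 4 Å MS, PhMe, 100 °C
Reagents that add atoms: none
Why: Thermal dehydration gives an ortho-quinone methide that is trapped in an inverse-electron-demand hetero-Diels–Alder reaction by the styrene-like C=C of the allene (methylene carbon to the allene central carbon, oxygen to the benzylic carbon, as in flavan syntheses from styrenes), and because both bonds form on the face anti to the distal methyl group the allene axis sets C2 in the spatial arrangement of the target (the CIP label is S here only because the exocyclic alkene carbon ranks below the aryl group).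

**Step 6**
Reactants: 12 (2S,3Z)-3-ethylidene-5-hydroxy-2-[3,4,5-tris(benzyloxy)phenyl]-3,4-dihydro-2H-chromen-7-yl 3,4,5-tris(benzyloxy)benzoate
Product: 14 (2R)-5-hydroxy-3-oxo-2-[3,4,5-tris(benzyloxy)phenyl]-3,4-dihydro-2H-chromen-7-yl 3,4,5-tris(benzyloxy)benzoate, via vicinal diol 13 (not isolated)
Conditions: K2OsO4·2H2O (2 mol %), NMO (1.5 equiv), acetone/H2O, rt; then NaIO4 (2 equiv), 0 °C
Reagents that add atoms: N-methylmorpholine N-oxide, C[N+]1([O-])CCOCC1; water, O
Why: Upjohn dihydroxylation of the only C=C bond followed by periodate glycol cleavage (Lemieux–Johnson-type oxidative cleavage) removes the ethylidene carbon as acetaldehyde and unveils the C3 ketone under near-neutral conditions that neither oxidise the benzyloxy arenes nor enolise C2.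

**Step 7**
Reactants: 14 (2R)-5-hydroxy-3-oxo-2-[3,4,5-tris(benzyloxy)phenyl]-3,4-dihydro-2H-chromen-7-yl 3,4,5-tris(benzyloxy)benzoate
Product: 15 (2R,3R)-3,5-dihydroxy-2-[3,4,5-tris(benzyloxy)phenyl]-3,4-dihydro-2H-chromen-7-yl 3,4,5-tris(benzyloxy)benzoate
Conditions: L-Selectride (2.2 equiv), LiBr, THF, −78 °C; pH 7 buffer
Reagents that add atoms: none
Why: Substrate-controlled ketone reduction in which the bulky hydride attacks from the face opposite the adjacent 2-aryl group, giving the 2,3-cis (3R) alcohol as in the flavan-3-one to epi-flavan-3-ol reduction, while at −78 °C the ketone reacts much faster than the hindered aryl ester.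

**Step 8**
Reactants: 15 (2R,3R)-3,5-dihydroxy-2-[3,4,5-tris(benzyloxy)phenyl]-3,4-dihydro-2H-chromen-7-yl 3,4,5-tris(benzyloxy)benzoate
Product: 16 epigallocatechin 7-O-gallate, (2R,3R)-3,5-dihydroxy-2-(3,4,5-trihydroxyphenyl)-3,4-dihydro-2H-chromen-7-yl 3,4,5-trihydroxybenzoate
Conditions: H2 (1 atm), 20% Pd(OH)2/C, THF/MeOH, rt
Reagents that add atoms: none
Why: Palladium-catalysed hydrogenolysis cleaves the six benzyl ethers while the aryl ester, the ring ether and both stereocentres are untouched, which delivers the target.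

**Compound list**
1 | 2,4,6-trihydroxybenzaldehyde | O=Cc1c(O)cc(O)cc1O | starting material
2 | 3,4,5-tris(benzyloxy)benzoyl chloride | O=C(Cl)c1cc(OCc2ccccc2)c(OCc2ccccc2)c(OCc2ccccc2)c1 | starting material
3 | 4-formyl-3,5-dihydroxyphenyl 3,4,5-tris(benzyloxy)benzoate | O=Cc1c(O)cc(OC(=O)c2cc(OCc3ccccc3)c(OCc3ccccc3)c(OCc3ccccc3)c2)cc1O | intermediate
4 | 3,5-dihydroxy-4-(hydroxymethyl)phenyl 3,4,5-tris(benzyloxy)benzoate | OCc1c(O)cc(OC(=O)c2cc(OCc3ccccc3)c(OCc3ccccc3)c(OCc3ccccc3)c2)cc1O | intermediate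
5 | (2R)-but-3-yn-2-ol | C[C@@H](O)C#C | starting material
6 | (2R)-but-3-yn-2-yl methanesulfonate | C[C@@H](OS(C)(=O)=O)C#C | intermediate
7 | 5-bromo-1,2,3-tris(benzyloxy)benzene | Brc1cc(OCc2ccccc2)c(OCc2ccccc2)c(OCc2ccccc2)c1 | starting material
8 | [3,4,5-tris(benzyloxy)phenyl]magnesium bromide | Br[Mg]c1cc(OCc2ccccc2)c(OCc2ccccc2)c(OCc2ccccc2)c1 | intermediate
9 | [3,4,5-tris(benzyloxy)phenyl]copper(I) (as its MgBr2·LiBr complex) | [Cu]c1cc(OCc2ccccc2)c(OCc2ccccc2)c(OCc2ccccc2)c1 | intermediate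
10 | (Sa)-1,2,3-tris(benzyloxy)-5-(buta-1,2-dien-1-yl)benzene | [H]C(c1cc(OCc2ccccc2)c(OCc2ccccc2)c(OCc2ccccc2)c1)=[C@]=C([H])C | intermediate
11 | 5-hydroxy-4-methylidene-3-oxocyclohexa-1,5-dien-1-yl 3,4,5-tris(benzyloxy)benzoate (ortho-quinone methide) | C=C1C(=O)C=C(OC(=O)c2cc(OCc3ccccc3)c(OCc3ccccc3)c(OCc3ccccc3)c2)C=C1O | intermediate
12 | (2S,3Z)-3-ethylidene-5-hydroxy-2-[3,4,5-tris(benzyloxy)phenyl]-3,4-dihydro-2H-chromen-7-yl 3,4,5-tris(benzyloxy)benzoate | O=C(Oc1cc(O)c2c(c1)O[C@H](c1cc(OCc3ccccc3)c(OCc3ccccc3)c(OCc3ccccc3)c1)/C(=C\C)C2)c1cc(OCc2ccccc2)c(OCc2ccccc2)c(OCc2ccccc2)c1 | intermediate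
13 | (2R)-3,5-dihydroxy-3-(1-hydroxyethyl)-2-[3,4,5-tris(benzyloxy)phenyl]-3,4-dihydro-2H-chromen-7-yl 3,4,5-tris(benzyloxy)benzoate (diol, mixture at the two new centres) | O=C(Oc1cc(O)c2c(c1)O[C@H](c1cc(OCc3ccccc3)c(OCc3ccccc3)c(OCc3ccccc3)c1)C(O)(C(C)O)C2)c1cc(OCc2ccccc2)c(OCc2ccccc2)c(OCc2ccccc2)c1 | intermediate
14 | (2R)-5-hydroxy-3-oxo-2-[3,4,5-tris(benzyloxy)phenyl]-3,4-dihydro-2H-chromen-7-yl 3,4,5-tris(benzyloxy)benzoate | O=C(Oc1cc(O)c2c(c1)O[C@H](c1cc(OCc3ccccc3)c(OCc3ccccc3)c(OCc3ccccc3)c1)C(=O)C2)c1cc(OCc2ccccc2)c(OCc2ccccc2)c(OCc2ccccc2)c1 | intermediate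
15 | (2R,3R)-3,5-dihydroxy-2-[3,4,5-tris(benzyloxy)phenyl]-3,4-dihydro-2H-chromen-7-yl 3,4,5-tris(benzyloxy)benzoate | O=C(Oc1cc(O)c2c(c1)O[C@H](c1cc(OCc3ccccc3)c(OCc3ccccc3)c(OCc3ccccc3)c1)[C@H](O)C2)c1cc(OCc2ccccc2)c(OCc2ccccc2)c(OCc2ccccc2)c1 | intermediate
16 | epigallocatechin 7-O-gallate, (2R,3R)-3,5-dihydroxy-2-(3,4,5-trihydroxyphenyl)-3,4-dihydro-2H-chromen-7-yl 3,4,5-trihydroxybenzoate | O=C(Oc1cc(O)c2c(c1)O[C@H](c1cc(O)c(O)c(O)c1)[C@H](O)C2)c1cc(O)c(O)c(O)c1 | target

**Totals**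
Total step count: 8. Longest linear sequence: 6 steps (1, 2, 5, 6, 7, 8; equally 3, 4, 5, 6, 7, 8).

**Three steps most likely to fail**

Step 2. The salicyl alcohol 4 is labile, and borohydride can over-reduce it through the quinone methide. The fallback sets out from 3 and comes back at 12. Reductive amination of 3 (morpholine, NaBH(OAc)3, DCE, rt) gives the phenolic Mannich base 3,5-dihydroxy-4-(morpholin-4-ylmethyl)phenyl 3,4,5-tris(benzyloxy)benzoate F1. N-Methylation (MeI, MeCN, rt) gives the storable salt 4-{[2,6-dihydroxy-4-({3,4,5-tris(benzyloxy)benzoyl}oxy)phenyl]methyl}-4-methylmorpholin-4-ium iodide F2. Warming F2 with i-Pr2NEt and 10 in MeCN at 60 °C expels N-methylmorpholine to give 11, which 10 traps to give 12.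

Step 5. The quinone methide 11 may oligomerise or alkylate the free-phenol ring faster than it adds to 10. The fallback sets out from 4 and comes back at 12. Condensation of crude 4 with phenylboronic acid (PhMe, 4 Å MS, rt) gives the isolable cyclic boronate 5-hydroxy-2-phenyl-4H-1,3,2-benzodioxaborinin-7-yl 3,4,5-tris(benzyloxy)benzoate F3. Heating purified F3 with 10 (3 equiv, PhMe, 130 °C, sealed tube) releases 11 slowly by cycloreversion with loss of the boron fragment, so the diene never accumulates, and 12 forms as before.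

Step 7. L-Selectride may attack the aryl ester, or the lithium phenoxide may stall the reduction. The fallback sets out from 14 and comes back at 16. Enol silylation (TBSOTf, Et3N, CH2Cl2, −78 °C) gives the conjugated enol ether (2R)-3,5-bis(tert-butyldimethylsilyloxy)-2-[3,4,5-tris(benzyloxy)phenyl]-2H-chromen-7-yl 3,4,5-tris(benzyloxy)benzoate F4. Hydrogenation (H2, Pd(OH)2/C, THF/MeOH) adds hydrogen to C3=C4 anti to the 2-aryl group and removes the benzyl groups, giving (2R,3R)-3,5-bis(tert-butyldimethylsilyloxy)-2-(3,4,5-trihydroxyphenyl)-3,4-dihydro-2H-chromen-7-yl 3,4,5-trihydroxybenzoate F5. HF·pyridine (THF, 0 °C) then gives 16.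

**Further compounds**
F1 | step 2 | 3,5-dihydroxy-4-(morpholin-4-ylmethyl)phenyl 3,4,5-tris(benzyloxy)benzoate | O=C(Oc1cc(O)c(CN2CCOCC2)c(O)c1)c1cc(OCc2ccccc2)c(OCc2ccccc2)c(OCc2ccccc2)c1
F2 | step 2 | 4-{[2,6-dihydroxy-4-({3,4,5-tris(benzyloxy)benzoyl}oxy)phenyl]methyl}-4-methylmorpholin-4-ium iodide | C[N+]1(Cc2c(O)cc(OC(=O)c3cc(OCc4ccccc4)c(OCc4ccccc4)c(OCc4ccccc4)c3)cc2O)CCOCC1.[I-]
F3 | step 5 | 5-hydroxy-2-phenyl-4H-1,3,2-benzodioxaborinin-7-yl 3,4,5-tris(benzyloxy)benzoate | O=C(Oc1cc(O)c2COB(c3ccccc3)Oc2c1)c1cc(OCc2ccccc2)c(OCc2ccccc2)c(OCc2ccccc2)c1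
F4 | step 7 | (2R)-3,5-bis(tert-butyldimethylsilyloxy)-2-[3,4,5-tris(benzyloxy)phenyl]-2H-chromen-7-yl 3,4,5-tris(benzyloxy)benzoate | O=C(Oc1cc(O[Si](C)(C)C(C)(C)C)c2c(c1)O[C@H](c1cc(OCc3ccccc3)c(OCc3ccccc3)c(OCc3ccccc3)c1)C(O[Si](C)(C)C(C)(C)C)=C2)c1cc(OCc2ccccc2)c(OCc2ccccc2)c(OCc2ccccc2)c1
F5 | step 7 | (2R,3R)-3,5-bis(tert-butyldimethylsilyloxy)-2-(3,4,5-trihydroxyphenyl)-3,4-dihydro-2H-chromen-7-yl 3,4,5-trihydroxybenzoate | O=C(Oc1cc(O[Si](C)(C)C(C)(C)C)c2c(c1)O[C@H](c1cc(O)c(O)c(O)c1)[C@H](O[Si](C)(C)C(C)(C)C)C2)c1cc(O)c(O)c(O)c1
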